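**Retrosynthetic overview**
1. Target 21 ← global O-demethylation of nonamethyl ether 20 ← double Ullmann etherification (rings A and E) of bis-phenol 18, whose two hindered OH groups are unveiled from heptamethyl ether 17.
2. Ring D and the furan ← key intermolecular Michael addition–elimination of dibenzodioxinol 13 (through C9) to 2,3-dibromo-5-methoxy-1,4-benzoquinone 6, then O-cyclisation.
3. Dioxin (rings B/C) ← two successive vinylic substitutions on the same quinone 6 by the catechol of 5-hydroxyvanillin, ordered by a PMB group; CHO → OH later by Baeyer–Villiger oxidation.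
4. Quinone 6 and the catechol both come from 5-bromovanillin; rings A/E come from 1-iodo-3,5-dimethoxybenzene.
5. Ring order: dioxin (B/C) → ring D with furan → aryl ethers A and E → deprotection.

Assumption: the target SMILES has no stereocentre or stereogenic axis, so the compound is achiral and no enantiocontrol is needed.

Labels: rings B/C are numbered as dibenzo[b,e][1,4]dioxine in the eckol sense (ring B C1–C4, O5, ring C C6–C9, O10). Ring D carbons are D1 (bonded to the furan O, which sits on C8), D2, D3, D4, D5 and D6 (bonded to C9). Rings A and E are the 3,5-dioxygenated phenyl groups on O–C4 and O–D2.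

**Route**

Step 1
Reactants: 1 5-bromovanillin (3-bromo-4-hydroxy-5-methoxybenzaldehyde)
Product: 2 5-hydroxyvanillin (3,4-dihydroxy-5-methoxybenzaldehyde)
Conditions: NaOH (aq), Cu powder (cat.), reflux, N2; then HCl (aq)
Reagents that add atoms: sodium hydroxide [Na+].[OH-]
Why: Copper-catalysed Ullmann-type hydroxylation of the aryl bromide ortho to the phenoxide gives the catechol; no stereocentre is formed.

Step 2
Reactants: 2 5-hydroxyvanillin
Product: 3 3-hydroxy-5-methoxy-4-[(4-methoxybenzyl)oxy]benzaldehyde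
Conditions: 4-methoxybenzyl chloride (1.05 equiv), NaHCO3, NaI (cat.), DMF, 40 °C
Reagents that add atoms: 4-methoxybenzyl chloride COc1ccc(CCl)cc1
Why: Regioselective Williamson etherification, because the weak base ionises only the more acidic 4-OH para to the formyl group, leaving the 3-OH (future O10) free.

Step 3
Reactants: 1 5-bromovanillin
Product: 4 2,3-dibromo-4-hydroxy-5-methoxybenzaldehyde (5,6-dibromovanillin)
Conditions: Br2 (1.2 equiv), Fe powder (cat.), AcOH, 60 °C
Reagents that add atoms: bromine BrBr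
Why: Electrophilic aromatic bromination (FeBr3 formed in situ) at the free position para to the methoxy group.

Step 4
Reactants: 4 2,3-dibromo-4-hydroxy-5-methoxybenzaldehyde
Product: 5 2,3-dibromo-5-methoxybenzene-1,4-diol
Conditions: H2O2 (30% aq), NaOH (aq), 0 °C to rt, N2; then HCl (aq)
Reagents that add atoms: hydrogen peroxide OO
Why: Dakin oxidation of a para-hydroxybenzaldehyde (hydroperoxide addition, aryl migration, formate hydrolysis) gives the hydroquinone.

Step 5
Reactants: 5 2,3-dibromo-5-methoxybenzene-1,4-diol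
Product: 6 2,3-dibromo-5-methoxy-1,4-benzoquinone
Conditions: NaIO4, CH2Cl2/H2O, rt
Reagents that add atoms: none
Why: Two-electron periodate oxidation of the hydroquinone to the para-quinone.

Step 6
Reactants: 3 3-hydroxy-5-methoxy-4-[(4-methoxybenzyl)oxy]benzaldehyde; 6 2,3-dibromo-5-methoxy-1,4-benzoquinone
Product: 7 3-[(2-bromo-4-methoxy-3,6-dioxocyclohexa-1,4-dien-1-yl)oxy]-5-methoxy-4-[(4-methoxybenzyl)oxy]benzaldehyde
Conditions: K2CO3, MeCN, 0 °C to rt (1:1 stoichiometry)
Reagents that add atoms: none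
Why: Vinylic addition–elimination (oxa-Michael addition then loss of bromide), in which the phenoxide attacks C2 of 6, the C–Br carbon para to OMe and β to the carbonyl that is not deactivated as a vinylogous ester.

Step 7
Reactants: 7 aryloxy-bromoquinone
Product: 9 3,6-dimethoxy-1,4-dioxo-1,4-dihydrodibenzo[b,e][1,4]dioxine-8-carbaldehyde, via de-PMB phenol 8 (not isolated)
Conditions: TFA, pentamethylbenzene, CH2Cl2, 0 °C; evaporate; then K2CO3, DMF, rt
Reagents that add atoms: none
Why: Acidolysis of the PMB ether (cation trapped by pentamethylbenzene) frees the second catechol OH, whose phenoxide closes the 1,4-dioxin by intramolecular addition–elimination at the remaining C–Br, fixing the eckol regiochemistry.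

Step 8
Reactants: 9 dioxin-quinone aldehyde
Product: 11 1,3,4,6-tetramethoxydibenzo[b,e][1,4]dioxine-8-carbaldehyde, via hydroquinone 10 (not isolated)
Conditions: Na2S2O4, THF/H2O, rt; then MeI, K2CO3, DMF, 40 °C, N2
Reagents that add atoms: iodomethane CI
Why: Dithionite reduction of the quinone followed by Williamson O-methylation of the hydroquinone; this makes ring C electron-rich enough for the next step.

Step 9
Reactants: 11 1,3,4,6-tetramethoxydibenzo[b,e][1,4]dioxine-8-carbaldehyde
Product: 13 1,3,4,6-tetramethoxydibenzo[b,e][1,4]dioxin-8-ol, via aryl formate 12 (not isolated)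
Conditions: mCPBA, CH2Cl2, 0 °C to rt; then K2CO3 (cat.), MeOH, rt
Reagents that add atoms: mCPBA O=C(OO)c1cccc(Cl)c1
Why: Baeyer–Villiger oxidation with aryl migration (favoured by the para aryloxy donor O5) gives the formate, which is methanolysed to the phenol.

Step 10
Reactants: 13 1,3,4,6-tetramethoxydibenzo[b,e][1,4]dioxin-8-ol; 6 2,3-dibromo-5-methoxy-1,4-benzoquinone (1.1 equiv)
Product: 15 pentacyclic furanoquinone (1,3,4,6-tetramethoxy core; ring D as D3-methoxy-D2,D5-dione), via aryl-bromoquinone 14 (not isolated)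
Conditions: pyridine, N2, rt to 80 °C
Reagents that add atoms: none
Why: Key intermolecular Michael addition of the phenol (reacting as a vinylogous enol through C9, which is ortho to 8-OH, para to 6-OMe and flanked only by the tied-back dioxin oxygen) to C2 of the quinone with β-elimination of bromide, followed by intramolecular oxa-Michael addition–elimination of O8 at the second C–Br to close the furan.

Step 11
Reactants: 15 pentacyclic furanoquinone
Product: 17 1,3,4,6,D2,D3,D5-heptamethoxy pentacycle, via hydroquinone 16 (not isolated)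
Conditions: Na2S2O4, THF/H2O, rt; then MeI, K2CO3, DMF, 40 °C, N2
Reagents that add atoms: iodomethane CI
Why: Dithionite reduction of the ring D quinone and Williamson O-methylation of the resulting hydroquinone.

Step 12
Reactants: 17 heptamethoxy pentacycle
Product: 18 4,D2-dihydroxy-1,3,6,D3,D5-pentamethoxy pentacycle
Conditions: BCl3 (2.5 equiv), CH2Cl2, −40 to 0 °C; then H2O
Reagents that add atoms: none
Why: Chelation-controlled Lewis-acid demethylation, selective for the two "central", out-of-plane methoxy groups of 1,2,3-trioxygenated arrays (C4-OMe between O5 and 3-OMe; D2-OMe between the furan O and D3-OMe).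

Step 13
Reactants: 18 4,D2-dihydroxy pentacycle; 19 1-iodo-3,5-dimethoxybenzene (2.5 equiv)
Product: 20 4,D2-bis(3,5-dimethoxyphenoxy)-1,3,6,D3,D5-pentamethoxy pentacycle (nonamethyl ether of the target)
Conditions: CuI (20 mol %), picolinic acid (40 mol %), K3PO4, DMSO, 90 °C, N2
Reagents that add atoms: none
Why: Twofold copper-catalysed Ullmann diaryl ether synthesis, using the picolinic acid ligand system that tolerates 2,6-dioxygenated phenols, installs rings A and E together.

Step 14
Reactants: 20 nonamethyl ether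
Product: 21 phlorofucofuroeckol A
Conditions: BBr3 (excess), CH2Cl2, −78 °C to rt; then MeOH/H2O, work-up under N2
Reagents that add atoms: none
Why: Global Lewis-acid cleavage of the nine aryl methyl ethers; the diaryl ether, dioxin and furan C–O bonds are inert to BBr3, and the product is achiral.

**Compound list**
1 | 5-bromovanillin (3-bromo-4-hydroxy-5-methoxybenzaldehyde) | O=Cc1cc(OC)c(O)c(Br)c1 | starting material
2 | 5-hydroxyvanillin (3,4-dihydroxy-5-methoxybenzaldehyde) | O=Cc1cc(OC)c(O)c(O)c1 | intermediate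
3 | 3-hydroxy-5-methoxy-4-[(4-methoxybenzyl)oxy]benzaldehyde | O=Cc1cc(OC)c(OCc2ccc(OC)cc2)c(O)c1 | intermediate
4 | 2,3-dibromo-4-hydroxy-5-methoxybenzaldehyde | O=Cc1cc(OC)c(O)c(Br)c1Br | intermediate
5 | 2,3-dibromo-5-methoxybenzene-1,4-diol | Oc1cc(OC)c(O)c(Br)c1Br | intermediate
6 | 2,3-dibromo-5-methoxy-1,4-benzoquinone | O=C1C=C(OC)C(=O)C(Br)=C1Br | intermediate
7 | 3-[(2-bromo-4-methoxy-3,6-dioxocyclohexa-1,4-dien-1-yl)oxy]-5-methoxy-4-[(4-methoxybenzyl)oxy]benzaldehyde | O=Cc1cc(OC)c(OCc2ccc(OC)cc2)c(OC2=C(Br)C(=O)C(OC)=CC2=O)c1 | intermediate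
8 | 3-[(2-bromo-4-methoxy-3,6-dioxocyclohexa-1,4-dien-1-yl)oxy]-4-hydroxy-5-methoxybenzaldehyde (formed in situ) | O=Cc1cc(OC)c(O)c(OC2=C(Br)C(=O)C(OC)=CC2=O)c1 | intermediate
9 | 3,6-dimethoxy-1,4-dioxo-1,4-dihydrodibenzo[b,e][1,4]dioxine-8-carbaldehyde | O=Cc1cc(OC)c2c(c1)OC1=C(O2)C(=O)C(OC)=CC1=O | intermediate
10 | 1,4-dihydroxy-3,6-dimethoxydibenzo[b,e][1,4]dioxine-8-carbaldehyde (formed in situ) | O=Cc1cc(OC)c2c(c1)Oc1c(O2)c(O)c(OC)cc1O | intermediate
11 | 1,3,4,6-tetramethoxydibenzo[b,e][1,4]dioxine-8-carbaldehyde | O=Cc1cc(OC)c2c(c1)Oc1c(O2)c(OC)c(OC)cc1OC | intermediate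
12 | 1,3,4,6-tetramethoxydibenzo[b,e][1,4]dioxin-8-yl formate (formed in situ) | O=COc1cc(OC)c2c(c1)Oc1c(O2)c(OC)c(OC)cc1OC | intermediate
13 | 1,3,4,6-tetramethoxydibenzo[b,e][1,4]dioxin-8-ol | Oc1cc(OC)c2c(c1)Oc1c(O2)c(OC)c(OC)cc1OC | intermediate
14 | 2-(8-hydroxy-1,3,4,6-tetramethoxydibenzo[b,e][1,4]dioxin-9-yl)-3-bromo-5-methoxy-1,4-benzoquinone (formed in situ) | Oc1cc(OC)c2Oc3c(OC)c(OC)cc(OC)c3Oc2c1C1=C(Br)C(=O)C(OC)=CC1=O | intermediate
15 | pentacyclic furanoquinone: 1,3,4,6-tetramethoxy core, ring D as D3-methoxy-D2,D5-dione | O=C1C=C(OC)C(=O)c2oc3cc(OC)c4Oc5c(OC)c(OC)cc(OC)c5Oc4c3c12 | intermediate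
16 | D2,D5-dihydroxy-1,3,4,6,D3-pentamethoxy pentacycle (formed in situ) | Oc1cc(OC)c(O)c2oc3cc(OC)c4Oc5c(OC)c(OC)cc(OC)c5Oc4c3c12 | intermediate
17 | 1,3,4,6,D2,D3,D5-heptamethoxy pentacycle | COc1cc(OC)c(OC)c2oc3cc(OC)c4Oc5c(OC)c(OC)cc(OC)c5Oc4c3c12 | intermediate
18 | 4,D2-dihydroxy-1,3,6,D3,D5-pentamethoxy pentacycle | COc1cc(OC)c(O)c2oc3cc(OC)c4Oc5c(O)c(OC)cc(OC)c5Oc4c3c12 | intermediate
19 | 1-iodo-3,5-dimethoxybenzene | COc1cc(I)cc(OC)c1 | starting material
20 | 4,D2-bis(3,5-dimethoxyphenoxy)-1,3,6,D3,D5-pentamethoxy pentacycle | COc1cc(OC)c(Oc6cc(OC)cc(OC)c6)c2oc3cc(OC)c4Oc5c(Oc6cc(OC)cc(OC)c6)c(OC)cc(OC)c5Oc4c3c12 | intermediate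
21 | phlorofucofuroeckol A | Oc1cc(O)cc(Oc2c(O)cc(O)c3c2Oc2c(O)cc4oc5c(Oc6cc(O)cc(O)c6)c(O)cc(O)c5c4c2O3)c1 | target

**Count**
Total steps: 14. Longest linear sequence: 12 steps (1 → 4 → 5 → 6 → 7 → 9 → 11 → 13 → 15 → 17 → 18 → 20 → 21).

**Three steps most likely to fail**

Step 10 (key Michael addition and furan closure). The phenol could react through C7 instead of C9; the preference for C9 is an electronic and steric argument, not a blocked position. O-arylation before C-attack would misplace the ring D methoxy group. The C–C bond is also formed at a fully substituted quinone carbon. The fallback sets out from 13 (quinone partner made from 1) and comes back at 15 through 14. Dakin oxidation of 1 (H2O2, NaOH) gives 2-bromo-6-methoxybenzene-1,4-diol F1, and NaIO4 oxidises it to 2-bromo-6-methoxy-1,4-benzoquinone F2. Phenol 13 then adds in NaOAc-buffered AcOH to the unsubstituted C3–H of F2 (2.2 equiv), which is β to the carbonyl not deactivated by OMe. This is a Michael addition at an unhindered carbon without a leaving group, where O-attack is reversible, and it gives the aryl hydroquinone F3. The second equivalent of F2 oxidises F3 to the same aryl-bromoquinone 14, and K2CO3 in DMF closes the furan to 15.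

Step 12 (twofold selective demethylation). BCl3 may cleave other methyl ethers or continue to catechols. The fallback sets out from 17 and comes back at 21; it differentiates the oxygens by steric acylation at the hydroquinone stage instead of by Lewis-acid demethylation. (NH4)2Ce(NO3)6 in MeCN/H2O oxidises both para-dimethoxy rings of 17 to the bis-quinone F4. Na2S2O4 reduces it to the tetraol F5. Pivaloyl chloride (2.2 equiv) in pyridine at −20 °C esterifies only the two less hindered hydroxyls (C1-OH and D5-OH, each with a free ortho C–H), giving the bis-pivalate F6 with the hindered C4-OH and D2-OH free. Ullmann coupling with 19 under the step 13 conditions gives the bis-aryl ether F7. K2CO3 in MeOH removes the pivalates to give the diol F8, and BBr3 then gives 21.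

Step 13 (twofold Ullmann etherification of 2,6-dioxygenated phenols). It may stall at mono-arylation or oxidise the electron-rich phenol. The fallback sets out from 18 (arylating agent made from 19) and comes back at 20; it is a metal-free ligand coupling at hypervalent iodine. 19 is oxidised with mCPBA and TsOH·H2O in CH2Cl2 and then treated with 1,3,5-trimethoxybenzene to give (3,5-dimethoxyphenyl)(2,4,6-trimethoxyphenyl)iodonium tosylate F9. KOtBu and F9 in THF at rt to 40 °C transfer the 3,5-dimethoxyphenyl group to both phenoxides of 18 (the trimethoxyphenyl acts as the non-transferred ligand), giving 20.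

**Further compounds**
F1 | step 10 | 2-bromo-6-methoxybenzene-1,4-diol | Oc1cc(OC)c(O)c(Br)c1
F2 | step 10 | 2-bromo-6-methoxy-1,4-benzoquinone | O=C1C=C(OC)C(=O)C(Br)=C1
F3 | step 10 | 2-(8-hydroxy-1,3,4,6-tetramethoxydibenzo[b,e][1,4]dioxin-9-yl)-3-bromo-5-methoxybenzene-1,4-diol | Oc1cc(OC)c2Oc3c(OC)c(OC)cc(OC)c3Oc2c1-c1c(Br)c(O)c(OC)cc1O
F4 | step 12 | pentacyclic bis-quinone: 3,6,D3-trimethoxy-1,4,D2,D5-tetraone | O=C1C=C(OC)C(=O)c2oc3cc(OC)c4OC5=C(Oc4c3c12)C(=O)C=C(OC)C5=O
F5 | step 12 | 1,4,D2,D5-tetrahydroxy-3,6,D3-trimethoxy pentacycle | Oc1cc(OC)c(O)c2oc3cc(OC)c4Oc5c(O)c(OC)cc(O)c5Oc4c3c12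
F6 | step 12 | 4,D2-dihydroxy-3,6,D3-trimethoxy pentacycle 1,D5-dipivalate | CC(C)(C)C(=O)Oc1cc(OC)c(O)c2oc3cc(OC)c4Oc5c(O)c(OC)cc(OC(=O)C(C)(C)C)c5Oc4c3c12
F7 | step 12 | 4,D2-bis(3,5-dimethoxyphenoxy)-3,6,D3-trimethoxy pentacycle 1,D5-dipivalate | CC(C)(C)C(=O)Oc1cc(OC)c(Oc6cc(OC)cc(OC)c6)c2oc3cc(OC)c4Oc5c(Oc6cc(OC)cc(OC)c6)c(OC)cc(OC(=O)C(C)(C)C)c5Oc4c3c12
F8 | step 12 | 4,D2-bis(3,5-dimethoxyphenoxy)-1,D5-dihydroxy-3,6,D3-trimethoxy pentacycle | Oc1cc(OC)c(Oc6cc(OC)cc(OC)c6)c2oc3cc(OC)c4Oc5c(Oc6cc(OC)cc(OC)c6)c(OC)cc(O)c5Oc4c3c12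
F9 | step 13 | (3,5-dimethoxyphenyl)(2,4,6-trimethoxyphenyl)iodonium 4-methylbenzenesulfonate | COc1cc(OC)cc([I+]c2c(OC)cc(OC)cc2OC)c1.Cc1ccc(cc1)S([O-])(=O)=O
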